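**Plan**
- Retrosynthesis: the C5′–C6′ bond is cut first (allyl–alkyl coupling), then O1–C8a and C4–C4a are cut together. This leaves aryl iodide 2, the linalool-derived bromo-alcohol 6 and the C6′–C12′ bromide 18.
- Enabling feature: on ring A, C8a (carrying O1) sits between C8 (methyl) and C4a (carrying C4). An ortho-methyl aryl iodide acquires exactly this 1,2,3-array by ortho-alkylation plus ipso-etherification, and C4–C3–C2(OH)(CH3) is the hydroborated vinyl end of linalool.
- Forward order: the dihydropyran ring B closes in step 4. The chain is then extended by allylic oxidation, bromination and copper-catalysed coupling with the Grignard reagent of 18; the C9′ ketone and the phenol are unveiled last.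
- Stereochemistry: C2 (R) is carried unchanged from (R)-linalool, C8′ (S) comes from a reagent-controlled anti-crotylboration, and the 3′E alkene comes from the E-selectivity of the SeO2 oxidation.

Key step: step 4

Numbering: chroman O1, C2–C4, C4a, C5–C8, C8a; side chain C1′ (on C2) to C12′, with methyls on C4′, C8′ and C12′.
Remark: (R)-(−)-linalool of high enantiomeric purity is assumed, because C2 of the target derives from it alone.
Remark: the C9′ carbinol configuration made in step 8 is erased in step 14; only C8′ has to be controlled there.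

**Step 1**
Reactants: 1 4-iodo-3-methylphenol
Product: 2 1-iodo-4-(methoxymethoxy)-2-methylbenzene
Conditions: NaH, MOMCl, THF, 0 °C to rt
Reagents that add atoms: chloromethyl methyl ether, COCCl
Why: Williamson-type O-alkylation of the sodium phenoxide with the reactive α-chloro ether installs a base-stable acetal that survives the carbonate, organometallic and oxidative steps ahead.

**Step 2**
Reactants: 3 (R)-linalool
Product: 5 (3R)-3,7-dimethyloct-6-ene-1,3-diol, via alkylborane 4 (not isolated)
Conditions: 9-BBN (2.2 equiv), THF, 0 °C to rt; then 3 M NaOH, 30% H2O2, 0 °C to rt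
Reagents that add atoms: hydrogen peroxide, OO (oxygen of the new hydroxyl); 9-borabicyclo[3.3.1]nonane, B1C2CCCC1CCC2 (its boron stays only in intermediate 4)
Why: Brown hydroboration–oxidation, in which bulky 9-BBN adds anti-Markovnikov to the monosubstituted vinyl group only, leaves the trisubstituted alkene alone and is oxidised with retention, so the carbinol stereocentre is not touched.

**Step 3**
Reactants: 5 (3R)-3,7-dimethyloct-6-ene-1,3-diol
Product: 6 (3R)-1-bromo-3,7-dimethyloct-6-en-3-ol
Conditions: CBr4, PPh3, CH2Cl2, 0 °C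
Reagents that add atoms: carbon tetrabromide, BrC(Br)(Br)Br
Why: Appel reaction, in which only the primary hydroxyl forms an alkoxyphosphonium ion that bromide can displace (SN2), the hindered tertiary hydroxyl staying free for the annulation.

**Step 4**
Reactants: 2 1-iodo-4-(methoxymethoxy)-2-methylbenzene; 6 (3R)-1-bromo-3,7-dimethyloct-6-en-3-ol
Product: 7 (2R)-6-(methoxymethoxy)-2,8-dimethyl-2-(4-methylpent-3-en-1-yl)chroman
Conditions: Pd(OAc)2 (10 mol %), 2-dicyclohexylphosphino-2′,6′-diisopropoxybiphenyl (RuPhos, 20 mol %), norbornene (1.5 equiv), Cs2CO3 (3 equiv), 6 (1.8 equiv), 1,4-dioxane, 100 °C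
Reagents that add atoms: none
Why: Proposed new method: zerovalent palladium inserts into the C–I bond of 2, norbornene inserts and the only free ortho C–H (future C4a) is palladated to an aryl–norbornyl palladacycle of divalent palladium, which adds the primary C–Br bond of 6 (tetravalent palladium) and reductively eliminates to forge C4–C4a; with both ortho positions then occupied (C8 methyl, new C4), norbornene is expelled by β-carbon elimination and the arylpalladium species is captured by the tethered tertiary alkoxide, C–O reductive elimination forming O1–C8a. The closest known reaction types are the Pd/norbornene annulation of aryl iodides with epoxides to 2,3-dihydrobenzofurans (same ortho-alkylation then ipso-etherification order, one ring atom fewer) and the phosphine-promoted palladium-catalysed intramolecular O-arylation of tertiary alcohols to 2,2-disubstituted chromans. Ring B closes by ipso C–O reductive elimination from a seven-membered oxapalladacycle, a net [4+2] annulation in which 6 supplies C4, C3, C2 and O1 and the arene supplies C4a and C8a. No stereocentre is created: C2 is a spectator quaternary carbinol carbon, so the configuration of 3 is carried over unchanged. The step needs site selectivity (alkylation at the single free ortho C–H, etherification at the ipso carbon), secured by the C8 methyl and the norbornene relay, and chemoselectivity for annulation over oxetane formation or β-hydride loss, secured by the weak heterogeneous base, the absence of a carbinol hydrogen and the excess of 6.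

**Step 5**
Reactants: 7 (2R)-6-(methoxymethoxy)-2,8-dimethyl-2-(4-methylpent-3-en-1-yl)chroman
Product: 9 (2E)-5-[(2R)-6-(methoxymethoxy)-2,8-dimethylchroman-2-yl]-2-methylpent-2-en-1-ol, via enal 8 (not isolated)
Conditions: SeO2 (0.3 equiv), t-BuOOH (70% aq.), salicylic acid (cat.), CH2Cl2, rt; then NaBH4, MeOH, 0 °C
Reagents that add atoms: selenium dioxide, O=[Se]=O (catalytic oxygen carrier); tert-butyl hydroperoxide, CC(C)(C)OO (terminal oxidant)
Why: Riley allylic oxidation (ene reaction then [2,3]-sigmatropic shift) attacks the more substituted alkene terminus and selects the (E)-methyl group, and the borohydride treatment returns the over-oxidised enal 8 to 9.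

**Step 6**
Reactants: 9 (2E)-5-[(2R)-6-(methoxymethoxy)-2,8-dimethylchroman-2-yl]-2-methylpent-2-en-1-ol
Product: 10 (2R)-2-[(3E)-5-bromo-4-methylpent-3-en-1-yl]-6-(methoxymethoxy)-2,8-dimethylchroman
Conditions: CBr4, PPh3, CH2Cl2, −20 to 0 °C; used without storage
Reagents that add atoms: carbon tetrabromide, BrC(Br)(Br)Br
Why: Appel bromination of the primary allylic alcohol under neutral conditions proceeds by direct SN2 displacement, so neither allylic transposition nor loss of the acetal is expected.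

**Step 7**
Reactants: 11 4-methylpent-3-en-1-ol
Product: 12 4-methylpent-3-enal
Conditions: Dess–Martin periodinane, NaHCO3, CH2Cl2, 0 °C to rt; filtered and used at once as a solution
Reagents that add atoms: none
Why: Dess–Martin oxidation under bicarbonate buffer gives the β,γ-unsaturated aldehyde without the base or acid that would move the double bond into conjugation.

**Step 8**
Reactants: 12 4-methylpent-3-enal
Product: 14 (3S,4R)-3,7-dimethylocta-1,6-dien-4-ol, via borinate 13 (not isolated)
Conditions: (E)-but-2-ene, KOt-Bu, n-BuLi, THF, −78 to −45 °C; (−)-Ipc2BOMe [from (+)-α-pinene], −78 °C; BF3·OEt2, −78 °C; then 12, −78 °C; then 3 M NaOH, 30% H2O2, 0 °C to rt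
Reagents that add atoms: (E)-but-2-ene, C/C=C/C (the four crotyl carbons); (−)-B-methoxydiisopinocampheylborane, COB([C@@H]1C[C@@H]2C[C@@H](C2(C)C)[C@H]1C)[C@@H]1C[C@@H]2C[C@@H](C2(C)C)[C@H]1C (its boron and terpene groups stay only in intermediate 13)
Why: Brown crotylboration through a closed chair (Zimmerman–Traxler) transition state, in which the (E)-crotyl geometry gives the anti relationship and the isopinocampheyl groups derived from (+)-α-pinene direct attack onto the Si face of the aldehyde, setting C8′ (3S in 14) as required and C9′ (4R, erased later).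

**Step 9**
Reactants: 14 (3S,4R)-3,7-dimethylocta-1,6-dien-4-ol
Product: 15 tert-butyl{[(3S,4R)-3,7-dimethylocta-1,6-dien-4-yl]oxy}dimethylsilane
Conditions: TBSOTf, 2,6-lutidine, CH2Cl2, −78 to 0 °C
Reagents that add atoms: tert-butyldimethylsilyl trifluoromethanesulfonate, CC(C)(C)[Si](C)(C)OS(=O)(=O)C(F)(F)F
Why: Silylation of the hindered secondary alcohol with the reactive silyl triflate gives an ether that tolerates hydroboration, Grignard formation and copper-catalysed coupling.

**Step 10**
Reactants: 15 tert-butyl{[(3S,4R)-3,7-dimethylocta-1,6-dien-4-yl]oxy}dimethylsilane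
Product: 17 (3S,4R)-4-[(tert-butyldimethylsilyl)oxy]-3,7-dimethyloct-6-en-1-ol, via alkylborane 16 (not isolated)
Conditions: 9-BBN, THF, 0 °C to rt; then 3 M NaOH, 30% H2O2, 0 °C
Reagents that add atoms: hydrogen peroxide, OO (oxygen of the new hydroxyl); 9-borabicyclo[3.3.1]nonane, B1C2CCCC1CCC2 (its boron stays only in intermediate 16)
Why: Brown hydroboration–oxidation with 9-BBN is selective for the terminal vinyl group over the trisubstituted alkene and places the hydroxyl on C6′ without affecting C8′.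

**Step 11**
Reactants: 17 (3S,4R)-4-[(tert-butyldimethylsilyl)oxy]-3,7-dimethyloct-6-en-1-ol
Product: 18 tert-butyl{[(3S,4R)-1-bromo-3,7-dimethyloct-6-en-4-yl]oxy}dimethylsilane
Conditions: CBr4, PPh3, CH2Cl2, 0 °C
Reagents that add atoms: carbon tetrabromide, BrC(Br)(Br)Br
Why: Appel reaction converts the unhindered primary alcohol into the bromide by SN2 displacement under neutral conditions that leave the silyl ether and the alkene intact.

**Step 12**
Reactants: 18 tert-butyl{[(3S,4R)-1-bromo-3,7-dimethyloct-6-en-4-yl]oxy}dimethylsilane; 10 (2R)-2-[(3E)-5-bromo-4-methylpent-3-en-1-yl]-6-(methoxymethoxy)-2,8-dimethylchroman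
Product: 20 (2R)-2-[(3E,8S,9R)-9-[(tert-butyldimethylsilyl)oxy]-4,8,12-trimethyltrideca-3,11-dien-1-yl]-6-(methoxymethoxy)-2,8-dimethylchroman, via Grignard reagent 19 (not isolated)
Conditions: Mg turnings, THF, 40 °C; then 10, Li2CuCl4 (5 mol %), THF, −78 to 0 °C
Reagents that add atoms: magnesium, [Mg] (present only in intermediate 19)
Why: Grignard formation followed by copper-catalysed sp3–sp3 cross-coupling (Li2CuCl4), in which the alkylcopper species displaces the primary allylic bromide at the α-carbon at low temperature, so the 3′E geometry and all stereocentres are carried through.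

**Step 13**
Reactants: 20 (2R)-2-[(3E,8S,9R)-9-[(tert-butyldimethylsilyl)oxy]-4,8,12-trimethyltrideca-3,11-dien-1-yl]-6-(methoxymethoxy)-2,8-dimethylchroman
Product: 21 (3E,8S,9R)-1-[(2R)-6-(methoxymethoxy)-2,8-dimethylchroman-2-yl]-4,8,12-trimethyltrideca-3,11-dien-9-ol
Conditions: TBAF, THF, rt to 40 °C
Reagents that add atoms: none
Why: Fluoride-induced desilylation, driven by the strong Si–F bond, frees the C9′ hydroxyl while the aryl acetal is inert to fluoride.

**Step 14**
Reactants: 21 (3E,8S,9R)-1-[(2R)-6-(methoxymethoxy)-2,8-dimethylchroman-2-yl]-4,8,12-trimethyltrideca-3,11-dien-9-ol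
Product: 22 (3E,8S)-1-[(2R)-6-(methoxymethoxy)-2,8-dimethylchroman-2-yl]-4,8,12-trimethyltrideca-3,11-dien-9-one
Conditions: Dess–Martin periodinane, NaHCO3, CH2Cl2, 0 °C
Reagents that add atoms: none
Why: Dess–Martin oxidation under bicarbonate buffer turns the secondary carbinol into the ketone without base or strong acid, so the α-stereocentre C8′ and the β,γ position of the C11′ alkene should persist.

**Step 15**
Reactants: 22 (3E,8S)-1-[(2R)-6-(methoxymethoxy)-2,8-dimethylchroman-2-yl]-4,8,12-trimethyltrideca-3,11-dien-9-one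
Product: 23 (2R)-2,8-dimethyl-2-[(3E,8S)-4,8,12-trimethyl-9-oxotrideca-3,11-dien-1-yl]chroman-6-ol (CNP0280076.1)
Conditions: NaHSO4·SiO2, wet CH2Cl2, rt, under argon
Reagents that add atoms: none
Why: Acid-catalysed hydrolysis of the aryl methoxymethyl acetal on the mild solid acid NaHSO4·SiO2 in an aprotic medium frees the phenol while keeping enolisation of the β,γ-unsaturated ketone slow.

**Compound list**
1 | 4-iodo-3-methylphenol | Cc1cc(O)ccc1I | starting material
2 | 1-iodo-4-(methoxymethoxy)-2-methylbenzene | Cc1cc(OCOC)ccc1I | intermediate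
3 | (R)-linalool, (3R)-3,7-dimethylocta-1,6-dien-3-ol | C=C[C@](C)(O)CCC=C(C)C | starting material
4 | 9-[(3S)-3-hydroxy-3,7-dimethyloct-6-en-1-yl]-9-borabicyclo[3.3.1]nonane (same spatial arrangement as 3; the descriptor changes by CIP priority only) | O[C@@](C)(CCB1C2CCCC1CCC2)CCC=C(C)C | intermediate
5 | (3R)-3,7-dimethyloct-6-ene-1,3-diol | O[C@@](C)(CCO)CCC=C(C)C | intermediate
6 | (3R)-1-bromo-3,7-dimethyloct-6-en-3-ol | O[C@@](C)(CCBr)CCC=C(C)C | intermediate
7 | (2R)-6-(methoxymethoxy)-2,8-dimethyl-2-(4-methylpent-3-en-1-yl)chroman | CC(C)=CCC[C@]1(C)CCc2cc(OCOC)cc(C)c2O1 | intermediate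
8 | (2E)-5-[(2R)-6-(methoxymethoxy)-2,8-dimethylchroman-2-yl]-2-methylpent-2-enal | O=C/C(C)=C/CC[C@]1(C)CCc2cc(OCOC)cc(C)c2O1 | intermediate
9 | (2E)-5-[(2R)-6-(methoxymethoxy)-2,8-dimethylchroman-2-yl]-2-methylpent-2-en-1-ol | OC/C(C)=C/CC[C@]1(C)CCc2cc(OCOC)cc(C)c2O1 | intermediate
10 | (2R)-2-[(3E)-5-bromo-4-methylpent-3-en-1-yl]-6-(methoxymethoxy)-2,8-dimethylchroman | BrC/C(C)=C/CC[C@]1(C)CCc2cc(OCOC)cc(C)c2O1 | intermediate
11 | 4-methylpent-3-en-1-ol | CC(C)=CCCO | starting material
12 | 4-methylpent-3-enal | CC(C)=CCC=O | intermediate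
13 | (3S,4R)-3,7-dimethylocta-1,6-dien-4-yl bis(isopinocampheyl)borinate | CC(C)=CC[C@@H](OB([C@@H]1C[C@@H]2C[C@@H](C2(C)C)[C@H]1C)[C@@H]1C[C@@H]2C[C@@H](C2(C)C)[C@H]1C)[C@@H](C)C=C | intermediate
14 | (3S,4R)-3,7-dimethylocta-1,6-dien-4-ol | CC(C)=CC[C@@H](O)[C@@H](C)C=C | intermediate
15 | tert-butyl{[(3S,4R)-3,7-dimethylocta-1,6-dien-4-yl]oxy}dimethylsilane | CC(C)=CC[C@@H](O[Si](C)(C)C(C)(C)C)[C@@H](C)C=C | intermediate
16 | 9-[(3S,4R)-4-[(tert-butyldimethylsilyl)oxy]-3,7-dimethyloct-6-en-1-yl]-9-borabicyclo[3.3.1]nonane | CC(C)=CC[C@@H](O[Si](C)(C)C(C)(C)C)[C@@H](C)CCB1C2CCCC1CCC2 | intermediate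
17 | (3S,4R)-4-[(tert-butyldimethylsilyl)oxy]-3,7-dimethyloct-6-en-1-ol | CC(C)=CC[C@@H](O[Si](C)(C)C(C)(C)C)[C@@H](C)CCO | intermediate
18 | tert-butyl{[(3S,4R)-1-bromo-3,7-dimethyloct-6-en-4-yl]oxy}dimethylsilane | CC(C)=CC[C@@H](O[Si](C)(C)C(C)(C)C)[C@@H](C)CCBr | intermediate
19 | {(3S,4R)-4-[(tert-butyldimethylsilyl)oxy]-3,7-dimethyloct-6-en-1-yl}magnesium bromide | CC(C)=CC[C@@H](O[Si](C)(C)C(C)(C)C)[C@@H](C)CC[Mg]Br | intermediate
20 | (2R)-2-[(3E,8S,9R)-9-[(tert-butyldimethylsilyl)oxy]-4,8,12-trimethyltrideca-3,11-dien-1-yl]-6-(methoxymethoxy)-2,8-dimethylchroman | CC(C)=CC[C@@H](O[Si](C)(C)C(C)(C)C)[C@@H](C)CCC/C(C)=C/CC[C@]1(C)CCc2cc(OCOC)cc(C)c2O1 | intermediate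
21 | (3E,8S,9R)-1-[(2R)-6-(methoxymethoxy)-2,8-dimethylchroman-2-yl]-4,8,12-trimethyltrideca-3,11-dien-9-ol | CC(C)=CC[C@@H](O)[C@@H](C)CCC/C(C)=C/CC[C@]1(C)CCc2cc(OCOC)cc(C)c2O1 | intermediate
22 | (3E,8S)-1-[(2R)-6-(methoxymethoxy)-2,8-dimethylchroman-2-yl]-4,8,12-trimethyltrideca-3,11-dien-9-one | CC(C)=CCC(=O)[C@@H](C)CCC/C(C)=C/CC[C@]1(C)CCc2cc(OCOC)cc(C)c2O1 | intermediate
23 | (2R)-2,8-dimethyl-2-[(3E,8S)-4,8,12-trimethyl-9-oxotrideca-3,11-dien-1-yl]chroman-6-ol | CC(C)=CCC(=O)[C@@H](C)CCC/C(C)=C/CC[C@]1(C)CCc2cc(O)cc(C)c2O1 | target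

**Step count**
Total: 15 steps.
Longest linear sequence: 9 steps (3 to 23 through steps 2, 3, 4, 5, 6, 12, 13, 14, 15; the arm from 11 through steps 7–15 is equally long).

**Steps most likely to fail, with fallbacks**

Step 4. The ortho-alkylation may be outrun by 4-exo cyclisation of the bromo-alcohol, or C–O reductive elimination may be too slow, so that the arylpalladium species is reduced at the ipso carbon instead of closing ring B. The fallback uses known reactions only; it sets out from alkylborane 4 (generated from 3 as in step 2) and returns at 7. Commercial 3-methyl-4-nitrophenol F1 is methoxymethylated (NaH, MOMCl, THF) to 4-(methoxymethoxy)-2-methyl-1-nitrobenzene F2, reduced (H2, Pd on carbon, EtOAc) to 4-(methoxymethoxy)-2-methylaniline F3 and iodinated ortho to nitrogen (NIS, MeCN, 0 °C) to 2-iodo-4-(methoxymethoxy)-6-methylaniline F4. Sandmeyer bromination (t-BuONO, CuBr2, MeCN) then gives 2-bromo-1-iodo-5-(methoxymethoxy)-3-methylbenzene F5. B-alkyl Suzuki–Miyaura coupling of 4 with F5 at the C–I bond (PdCl2(dppf), K3PO4, THF/H2O, rt) gives (3R)-1-[2-bromo-5-(methoxymethoxy)-3-methylphenyl]-3,7-dimethyloct-6-en-3-ol F6. Palladium-catalysed intramolecular O-arylation of the tertiary alcohol (Pd(OAc)2, 2-(di-tert-butylphosphino)-1,1′-binaphthyl, Cs2CO3, toluene, 80 °C) then closes ring B with retention at C2 and delivers 7.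

Step 12. The Grignard reagent may attack the allylic bromide with allylic transposition (SN2′), homocouple, or erode the 3′E geometry. The fallback sets out from 18 and 10 and returns at 20. Bromide 18 is converted with PhSO2Na (DMF, 60 °C) into tert-butyl{[(3S,4R)-3,7-dimethyl-1-(phenylsulfonyl)oct-6-en-4-yl]oxy}dimethylsilane F7. Its α-lithio derivative (n-BuLi, THF, −78 °C) is alkylated by 10 at the primary allylic carbon, a soft-carbanion SN2 process without transposition, to give (2R)-2-[(3E,8S,9R)-9-[(tert-butyldimethylsilyl)oxy]-4,8,12-trimethyl-6-(phenylsulfonyl)trideca-3,11-dien-1-yl]-6-(methoxymethoxy)-2,8-dimethylchroman F8 as a mixture of C6′ epimers. Buffered sodium amalgam (Na/Hg, Na2HPO4, MeOH/THF, −20 °C) removes the homoallylic sulfonyl group without moving the alkene and gives 20.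

Step 15. Under acid the C11′ double bond may migrate into conjugation with the ketone and C8′ may epimerise through enolisation before acetal cleavage is complete. The fallback sets out from 21 and returns at 23. The acetal is cleaved first, while no ketone is present (HCl, MeOH, rt), to give (2R)-2-[(3E,8S,9R)-9-hydroxy-4,8,12-trimethyltrideca-3,11-dien-1-yl]-2,8-dimethylchroman-6-ol F9. The phenol alone is silylated (TBSCl, imidazole, CH2Cl2, 0 °C) to (3E,8S,9R)-1-[(2R)-6-[(tert-butyldimethylsilyl)oxy]-2,8-dimethylchroman-2-yl]-4,8,12-trimethyltrideca-3,11-dien-9-ol F10. Buffered Dess–Martin oxidation gives (3E,8S)-1-[(2R)-6-[(tert-butyldimethylsilyl)oxy]-2,8-dimethylchroman-2-yl]-4,8,12-trimethyltrideca-3,11-dien-9-one F11. Acetic-acid-buffered fluoride (TBAF, AcOH, THF, 0 °C) then frees 23 under near-neutral conditions.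

**Further compounds**
F1 | step 4 | 3-methyl-4-nitrophenol | Cc1cc(O)ccc1[N+](=O)[O-]
F2 | step 4 | 4-(methoxymethoxy)-2-methyl-1-nitrobenzene | Cc1cc(OCOC)ccc1[N+](=O)[O-]
F3 | step 4 | 4-(methoxymethoxy)-2-methylaniline | Cc1cc(OCOC)ccc1N
F4 | step 4 | 2-iodo-4-(methoxymethoxy)-6-methylaniline | Cc1cc(OCOC)cc(I)c1N
F5 | step 4 | 2-bromo-1-iodo-5-(methoxymethoxy)-3-methylbenzene | Cc1cc(OCOC)cc(I)c1Br
F6 | step 4 | (3R)-1-[2-bromo-5-(methoxymethoxy)-3-methylphenyl]-3,7-dimethyloct-6-en-3-ol | O[C@@](C)(CCc1cc(OCOC)cc(C)c1Br)CCC=C(C)C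
F7 | step 12 | tert-butyl{[(3S,4R)-3,7-dimethyl-1-(phenylsulfonyl)oct-6-en-4-yl]oxy}dimethylsilane | CC(C)=CC[C@@H](O[Si](C)(C)C(C)(C)C)[C@@H](C)CCS(=O)(=O)c1ccccc1
F8 | step 12 | (2R)-2-[(3E,8S,9R)-9-[(tert-butyldimethylsilyl)oxy]-4,8,12-trimethyl-6-(phenylsulfonyl)trideca-3,11-dien-1-yl]-6-(methoxymethoxy)-2,8-dimethylchroman (C6′ epimers) | CC(C)=CC[C@@H](O[Si](C)(C)C(C)(C)C)[C@@H](C)CC(S(=O)(=O)c1ccccc1)C/C(C)=C/CC[C@]1(C)CCc2cc(OCOC)cc(C)c2O1
F9 | step 15 | (2R)-2-[(3E,8S,9R)-9-hydroxy-4,8,12-trimethyltrideca-3,11-dien-1-yl]-2,8-dimethylchroman-6-ol | CC(C)=CC[C@@H](O)[C@@H](C)CCC/C(C)=C/CC[C@]1(C)CCc2cc(O)cc(C)c2O1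
F10 | step 15 | (3E,8S,9R)-1-[(2R)-6-[(tert-butyldimethylsilyl)oxy]-2,8-dimethylchroman-2-yl]-4,8,12-trimethyltrideca-3,11-dien-9-ol | CC(C)=CC[C@@H](O)[C@@H](C)CCC/C(C)=C/CC[C@]1(C)CCc2cc(O[Si](C)(C)C(C)(C)C)cc(C)c2O1
F11 | step 15 | (3E,8S)-1-[(2R)-6-[(tert-butyldimethylsilyl)oxy]-2,8-dimethylchroman-2-yl]-4,8,12-trimethyltrideca-3,11-dien-9-one | CC(C)=CCC(=O)[C@@H](C)CCC/C(C)=C/CC[C@]1(C)CCc2cc(O[Si](C)(C)C(C)(C)C)cc(C)c2O1
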